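- west: left-handed substrate 0.50 M; right-handed substrate 0.50 M; reagent 3.8 equiv (fed, over 4.0 s); free catalyst 0.063 mol%; impurity 64 µM; run made earlier; the fed solution adds 0.10 times the starting volume
- flask: left-handed substrate 0.50 M; reagent 2.50 equiv (fed, over 4.0 s); free catalyst 0.063 mol%; impurity 64 µM; right-handed substrate 0.50 M; time 10 min; the fed solution adds 0.10 times the starting volume

- west (time / s: left-handed product / %, right-handed product / %, left-handed substrate / %): 10.0: 3.8, 1.6, 46.4; 12.0: 4.7, 1.7, 45.7; 25.0: 8.6, 3.6, 42.8; 60.0: 14.6, 6.3, 38.8

(standard deviation of a reading: 0.3 percentage points)

- free catalyst is single-handed; left-handed substrate and right-handed substrate are mirror images of each other, charged as a racemate, each of them at the stated concentration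
- every charge counts on the volume at the start, and the solution that is fed holds the whole dose
- the analysis behind the earlier runs scatters by 0.3 percentage points, standard deviation
- an excess is the difference of the two amounts in percent of their sum
- an excess is below zero if the other one leads

- left-handed product and right-handed product together, in percent of the left-handed substrate and right-handed substrate charged together, at 10 min
- excess of left-handed product over right-handed product in the product at 10 min
- whether the exchange between left-handed substrate and right-handed substrate keeps pace with the reaction: how far the product's excess at 10 min gets from its value without exchange to its value with instant exchange (above 80% keeps pace, below 20% hardly takes part, else lags behind)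

1. Start with amounts, in this flask: [free catalyst] is 315 µM and [impurity] is 64 µM, a share of 20.3%. I assume, and no reading tests this, that impurity takes catalyst one to one. What remains, 251 µM, is the working catalyst, the charged free catalyst minus the charged impurity. The west run has the same working catalyst.

2. Now climb the time scales of the west run, fastest first. The feed ends at 4.0 s.

3. At 60.0 s, left-handed substrate plus left-handed product stand at 53.4%, above the 50.0% charged, so the substrates interconvert. Their small gap, held against the pace at which left-handed product outruns right-handed, reads as an exchange half-time of 13.6 s, longer than the feed.

4. Define the depth as ln(1/(1−y)), with y the product fraction, which takes out the substrate's own running down. West depth grows at 0.00492 s⁻¹ from 12.0 s to 25.0 s, then at 0.00298 s⁻¹ up to 60.0 s. I read that as a catalyst half-life of 33.2 s, a rough reading given the scatter.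

5. Ten minutes are 18.1 such half-lives, so I expect the catalyst to die first: working catalyst, not time, sets the yield. Adding the tail to the west depth gives 0.334. I assume, unmeasured, that less reagent slows making and dying alike, so I commit to y near 28.4%. In the west run, the first depth rate above gives the substrates a half-life by reaction of 141 s, longer than the exchange half-time, so I expect a dynamic kinetic resolution that keeps pace, with the excess near the west value of 39.7%.

6. The forecast gives 24%, 40.5% and keeps pace, with a falling rate “suggesting catalyst death”. Its yield is lower than mine.

7. The flask gives 36.3%, 40.6% and keeps pace, 89% of the way, so the yield stands above both reckonings. In this flask, spent catalyst B holds 20.3% of the catalyst at 0.0667 min, the end of the feed, the share from step 1, and at 10.0 min free catalyst is down to 1.66% of its charge. The working catalyst 251 µM has bought a depth of 0.451, more than I read from the west run.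

    reagent + free catalyst + left-handed substrate → free catalyst + left-handed product (k = 29.0 M⁻² s⁻¹)
    reagent + free catalyst + right-handed substrate → free catalyst + right-handed product (k = 12.0 M⁻² s⁻¹)
    left-handed substrate ⇌ right-handed substrate (k = 0.0320 s⁻¹)
    free catalyst ⇌ dormant form (K = 0.460, k = 0.0160 s⁻¹)
    reagent + free catalyst → spent catalyst A (k = 0.0100 M⁻¹ s⁻¹)
    free catalyst + impurity → spent catalyst B (k = 44000 M⁻¹ s⁻¹)

8. Take the neighbour flask charged with 0.11 mol% of free catalyst. Its working catalyst is 486 µM, twice that of this flask, so with reagent, impurity and time held, scaling the depth gives y near 58.3%. The computed neighbour gives 57.2%.

(The runs stem from a simulated flask for substances that don't exist, noise included.)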